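## Retrosynthetic overview

1. The silyl ether is removed last. The C1 carbinol configuration is written by a sulfenate/sulfoxide [2,3] pair. The C1–C7 bond comes from an alkenylcerium side chain and (3R,4R)-3-bromo-4-chloro-4-methylcyclohexanone.
2. The six-membered carbocycle is not closed directly. It arises from exo-6-bromo-5-methylbicyclo[3.1.0]hexan-2-one by a ring-expanding addition of HCl that cuts the ring-fusion bond.
3. Enabling feature: in the target ring, C4(Me)(Cl) stands gamma to C1 (the former carbonyl carbon), with C5HBr and C6H2 between them. Joining C4 to C6 gives a cyclopropane (C4, C5, C6) fused to a cyclopentanone (C1, C2, C3, C4, C6) and conjugated with the C1 carbonyl, with a tertiary site ready to take chloride.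
4. The bicycle comes from an (E)-vinyl bromide diazoketone by enantioselective intramolecular cyclopropanation. The E geometry comes from carboalumination of pent-4-yn-1-ol, and the side-chain carbinol from a CBS reduction.
5. Ring order: cyclopropane and cyclopentanone form together (step 4), then the cyclohexanone (step 5).

Key step: step 5

Locants used in the text: C1 carbinol carbon, C2 and C3 the CH2CH2 unit, C4 the C(Me)Cl carbon, C5 the CHBr carbon, C6 the CH2 between C5 and C1, C7 the alkene carbon bonded to C1.

One calibration run of step 4 settles which ligand enantiomer gives the (1R,5R,6R) bicycle.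

## Route

Step 1
Reactants: 1 pent-4-yn-1-ol
Product: 3 (E)-5-bromo-4-methylpent-4-en-1-ol, via alkenylalane 2 (not isolated)
Conditions: Me3Al (3 equiv), Cp2ZrCl2 (0.25 equiv), CH2Cl2, 0 °C to rt; then NBS, THF, −30 to 0 °C; H2O
Reagents that add atoms: trimethylaluminium C[Al](C)C; N-bromosuccinimide O=C1CCC(=O)N1Br
Why: Negishi zirconium-catalysed carboalumination adds methyl and aluminium syn across the alkyne with aluminium at the terminus, and bromodealumination with retention should fix the E geometry that later becomes the exo C–Br bond.

Step 2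
Reactants: 3 (E)-5-bromo-4-methylpent-4-en-1-ol
Product: 4 (E)-5-bromo-4-methylpent-4-enoic acid
Conditions: TEMPO (0.2 equiv), PhI(OAc)2 (2.2 equiv), MeCN/H2O 1:1, rt
Reagents that add atoms: water O
Why: Oxoammonium (TEMPO) oxidation takes the primary alcohol through the aldehyde hydrate to the acid without touching the vinyl bromide, and no stereocentre is involved.

Step 3
Reactants: 4 (E)-5-bromo-4-methylpent-4-enoic acid
Product: 6 (E)-6-bromo-1-diazo-5-methylhex-5-en-2-one, via acid chloride 5 (not isolated)
Conditions: (COCl)2, DMF (cat), CH2Cl2, 0 °C to rt, concentrate; then TMSCHN2 (2 equiv), THF/MeCN, 0 °C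
Reagents that add atoms: oxalyl chloride O=C(Cl)C(=O)Cl (chlorine of 5); (trimethylsilyl)diazomethane C[Si](C)(C)C=[N+]=[N-]
Why: Acylation of a diazoalkane by an acid chloride (first stage of the Arndt–Eistert sequence) gives the terminal diazoketone under conditions that leave the alkene geometry intact.

Step 4
Reactants: 6 (E)-6-bromo-1-diazo-5-methylhex-5-en-2-one
Product: 7 (1R,5R,6R)-6-bromo-5-methylbicyclo[3.1.0]hexan-2-one (bromine exo, cis to methyl)
Conditions: Cu(MeCN)4PF6 (5 mol %), tBu-box (6 mol %, the enantiomer that delivers 7), CH2Cl2, rt, slow addition of 6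
Reagents that add atoms: none
Why: Enantioselective intramolecular cyclopropanation by a copper carbene closes the cyclopentanone and the cyclopropane in one suprafacial event, so the E geometry places bromine cis to methyl (exo) while the C2-symmetric bis(oxazoline) chooses the alkene face and with it all three stereocentres.

Step 5
Reactants: 7 (1R,5R,6R)-6-bromo-5-methylbicyclo[3.1.0]hexan-2-one
Product: 9 (3R,4R)-3-bromo-4-chloro-4-methylcyclohexan-1-one, via enol 8 (not isolated)
Conditions: HCl (4 M in 1,4-dioxane, 3 equiv), CH2Cl2, −20 to 0 °C; cold water wash, no base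
Reagents that add atoms: hydrogen chloride Cl
Why: Proposed new method: protonation of the carbonyl oxygen of 7 polarises the cyclopropane, the ring-fusion bond between the bridgehead CH next to the carbonyl and the methyl-bearing bridgehead breaks heterolytically while chloride enters at the tertiary carbon, and enol 8 tautomerises to 9, so the five-membered ring grows to six members by taking in the CHBr carbon. The closest known reaction type is the homoconjugate addition of HX to cyclopropyl ketones, in particular the acid-induced opening of 5-alkylbicyclo[3.1.0]hexan-2-ones to 4-substituted cyclohexanones, and what has not been shown is this opening with a bromine on the cyclopropane apex and stereospecific capture by chloride. No ring bond is formed, because the six-membered ring arises only by scission of the zero-atom bridge, so no closure mode has to be obeyed. The new C–Cl stereocentre is set by backside entry of chloride (inversion at the quaternary carbon), and if the cation becomes freer the neighbouring bromine bridges it and again enforces anti attack, so both paths give the trans (3R,4R) pair while the C–Br centre is carried over unchanged from the exo bromide. The step needs cleavage of the fusion bond rather than the bridgehead–CHBr bond, which the methyl group (tertiary cation character) and the bromine (slow substitution at the apex) secure, and it needs the C–Br bond to survive, which the exo configuration secures because ionisation of an exo cyclopropyl halide would require the outward disrotation to a trans allyl cation that a six-membered ring cannot hold. Loss of HBr from 8 or 9 is held back by cold, base-free handling and by the bromine emerging equatorial, nearly orthogonal to the enol pi system.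

Step 6
Reactants: 10 N-methoxy-N-methylacetamide; 11 2,3-dibromopropene
Product: 13 4-bromo-N-methoxy-N-methylpent-4-enamide, via lithium enolate 12 (not isolated)
Conditions: LDA, THF, −78 °C; then 11, DMPU, −78 to −20 °C
Reagents that add atoms: lithium diisopropylamide [Li]N(C(C)C)C(C)C (lithium of 12)
Why: Enolate alkylation by SN2 attack at the allylic CH2Br of 11 is expected because the vinylic bromide is inert, and no stereocentre is formed.

Step 7
Reactants: 13 4-bromo-N-methoxy-N-methylpent-4-enamide; 14 isopropenylmagnesium bromide
Product: 15 6-bromo-2-methylhepta-1,6-dien-3-one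
Conditions: 14 (0.5 M in THF), THF, 0 °C; 1 M HCl quench
Reagents that add atoms: none
Why: The Weinreb ketone synthesis stops at the chelated tetrahedral adduct, so only one isopropenyl group is transferred, and the acidic quench keeps the liberated amine from adding to the enone.

Step 8
Reactants: 15 6-bromo-2-methylhepta-1,6-dien-3-one
Product: 16 (3R)-6-bromo-2-methylhepta-1,6-dien-3-ol
Conditions: (S)-Me-CBS (0.2 equiv), catecholborane (1.5 equiv), toluene, −78 °C; aqueous work-up
Reagents that add atoms: none
Why: In the CBS reduction the isopropenyl group acts as the large and the CH2 chain as the small substituent, so the S catalyst should deliver hydride to the face that gives the R carbinol, and catecholborane at low temperature avoids hydroboration.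

Step 9
Reactants: 16 (3R)-6-bromo-2-methylhepta-1,6-dien-3-ol
Product: 17 [(3R)-6-bromo-2-methylhepta-1,6-dien-3-yl]oxy(tert-butyl)dimethylsilane
Conditions: TBSCl, imidazole, DMF, rt
Reagents that add atoms: tert-butyldimethylsilyl chloride CC(C)(C)[Si](C)(C)Cl
Why: Standard silylation masks the secondary allylic alcohol against tert-butyllithium, benzenesulfenyl chloride and the later [2,3] chemistry, and the stereocentre is untouched.

Step 10
Reactants: 17 [(3R)-6-bromo-2-methylhepta-1,6-dien-3-yl]oxy(tert-butyl)dimethylsilane; 9 (3R,4R)-3-bromo-4-chloro-4-methylcyclohexan-1-one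
Product: 20 (1R,3R,4R)-3-bromo-1-[(5R)-5-[tert-butyl(dimethyl)silyl]oxy-6-methylhepta-1,6-dien-2-yl]-4-chloro-4-methylcyclohexan-1-ol, via alkenyllithium 18 (not isolated), via alkenylcerium dichloride 19 (not isolated)
Conditions: t-BuLi (2 equiv), Et2O, −78 °C; CeCl3 (anhydrous), THF, −78 °C; then 9, −78 °C; AcOH quench at −78 °C
Reagents that add atoms: tert-butyllithium [Li]C(C)(C)C (lithium of 18); cerium trichloride Cl[Ce](Cl)Cl (cerium and chlorine of 19)
Why: In this organocerium 1,2-addition the weakly basic alkenylcerium should add faster than it enolises the beta-bromo ketone, approach along the equatorial trajectory from the face away from the axial C–Br bond of the favoured diaxial-dihalide chair, and so give mainly the (1R) carbinol, whose C1 configuration is provisional and is rewritten in steps 11 and 12.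

Step 11
Reactants: 20 (1R,3R,4R)-tertiary allylic alcohol (any C1 epimer present is carried along)
Product: 22 {[(5R)-2-[(3R,4R)-3-bromo-4-chloro-4-methylcyclohexylidene]-5-[tert-butyl(dimethyl)silyl]oxy-6-methylhept-6-en-1-yl]sulfinyl}benzene (mixture at sulfur and at the tetrasubstituted alkene), via benzenesulfenate 21 (not isolated)
Conditions: PhSCl (1.05 equiv), Et3N, CH2Cl2, −78 °C to rt
Reagents that add atoms: benzenesulfenyl chloride ClSc1ccccc1
Why: O-Sulfenylation is followed by the Mislow–Evans [2,3]-sigmatropic shift of 21 to the more stable primary allylic sulfoxide, C1 becomes trigonal so both carbinol epimers converge, and the isomerism at sulfur and at the alkene is of no consequence for the next step.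

Step 12
Reactants: 22 allylic sulfoxide
Product: 24 (1S,3R,4R)-3-bromo-1-[(5R)-5-[tert-butyl(dimethyl)silyl]oxy-6-methylhepta-1,6-dien-2-yl]-4-chloro-4-methylcyclohexan-1-ol, via (1S)-benzenesulfenate 23 (not isolated)
Conditions: P(OMe)3 (excess), MeOH, rt to 40 °C
Reagents that add atoms: none
Why: In the reverse Mislow–Evans rearrangement with a thiophile, 22 equilibrates with both epimeric sulfenates, and oxygen should arrive on the open ring face away from the C–Br bond that carbon used in step 10. The resulting (1S)-sulfenate 23 (O axial; alkenyl, Br and Cl equatorial) is also more stable and more exposed than its epimer, whose O–SPh group is 1,3-diaxial to bromine, so kinetic and Curtin–Hammett arguments both point to the (1S) carbinol, in line with the known use of such pairs to invert tertiary allylic carbinols.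

Step 13
Reactants: 24 (1S,3R,4R)-silyl ether
Product: 25 (1S,3R,4R)-3-bromo-4-chloro-1-[(5R)-5-hydroxy-6-methylhepta-1,6-dien-2-yl]-4-methylcyclohexan-1-ol (target)
Conditions: HF·pyridine, pyridine, THF, 0 °C to rt
Reagents that add atoms: none
Why: Buffered fluoride desilylation is neither basic enough to trigger Grob fragmentation or oxetane formation of the 1,3-bromohydrin nor acidic enough to ionise the tertiary allylic alcohol, and no stereocentre is touched.

## Compound list

1 | pent-4-yn-1-ol | C#CCCCO | starting material
2 | (E)-[5-(dimethylalumanyloxy)-2-methylpent-1-en-1-yl]dimethylalane | C[Al](C)OCCC/C(C)=C/[Al](C)C | intermediate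
3 | (E)-5-bromo-4-methylpent-4-en-1-ol | OCCC/C(C)=C/Br | intermediate
4 | (E)-5-bromo-4-methylpent-4-enoic acid | OC(=O)CC/C(C)=C/Br | intermediate
5 | (E)-5-bromo-4-methylpent-4-enoyl chloride | ClC(=O)CC/C(C)=C/Br | intermediate
6 | (E)-6-bromo-1-diazo-5-methylhex-5-en-2-one | [N-]=[N+]=CC(=O)CC/C(C)=C/Br | intermediate
7 | (1R,5R,6R)-6-bromo-5-methylbicyclo[3.1.0]hexan-2-one | O=C1CC[C@@]2(C)[C@H](Br)[C@@H]12 | intermediate
8 | (4R,5R)-5-bromo-4-chloro-4-methylcyclohex-1-en-1-ol | OC=1CC[C@@](C)(Cl)[C@H](Br)C=1 | intermediate
9 | (3R,4R)-3-bromo-4-chloro-4-methylcyclohexan-1-one | O=C1CC[C@@](C)(Cl)[C@H](Br)C1 | intermediate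
10 | N-methoxy-N-methylacetamide | CC(=O)N(C)OC | starting material
11 | 2,3-dibromopropene | C=C(Br)CBr | starting material
12 | lithium enolate of N-methoxy-N-methylacetamide | [Li]OC(=C)N(C)OC | intermediate
13 | 4-bromo-N-methoxy-N-methylpent-4-enamide | C=C(Br)CCC(=O)N(C)OC | intermediate
14 | isopropenylmagnesium bromide | CC(=C)[Mg]Br | starting material
15 | 6-bromo-2-methylhepta-1,6-dien-3-one | C=C(C)C(=O)CCC(Br)=C | intermediate
16 | (3R)-6-bromo-2-methylhepta-1,6-dien-3-ol | C=C(C)[C@H](O)CCC(Br)=C | intermediate
17 | [(3R)-6-bromo-2-methylhepta-1,6-dien-3-yl]oxy(tert-butyl)dimethylsilane | C=C(C)[C@H](O[Si](C)(C)C(C)(C)C)CCC(Br)=C | intermediate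
18 | alkenyllithium from 17 | C=C(C)[C@H](O[Si](C)(C)C(C)(C)C)CCC([Li])=C | intermediate
19 | alkenylcerium dichloride from 18 | C=C(C)[C@H](O[Si](C)(C)C(C)(C)C)CCC(=C)[Ce](Cl)Cl | intermediate
20 | (1R,3R,4R)-3-bromo-1-[(5R)-5-[tert-butyl(dimethyl)silyl]oxy-6-methylhepta-1,6-dien-2-yl]-4-chloro-4-methylcyclohexan-1-ol | C=C(C)[C@H](O[Si](C)(C)C(C)(C)C)CCC(=C)[C@@]1(O)CC[C@@](C)(Cl)[C@H](Br)C1 | intermediate
21 | benzenesulfenate ester of 20 | C=C(C)[C@H](O[Si](C)(C)C(C)(C)C)CCC(=C)[C@@]1(OSc2ccccc2)CC[C@@](C)(Cl)[C@H](Br)C1 | intermediate
22 | {[(5R)-2-[(3R,4R)-3-bromo-4-chloro-4-methylcyclohexylidene]-5-[tert-butyl(dimethyl)silyl]oxy-6-methylhept-6-en-1-yl]sulfinyl}benzene (mixture at S and at the alkene) | C=C(C)[C@H](O[Si](C)(C)C(C)(C)C)CCC(CS(=O)c1ccccc1)=C1CC[C@@](C)(Cl)[C@H](Br)C1 | intermediate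
23 | (1S)-benzenesulfenate ester of 24 | C=C(C)[C@H](O[Si](C)(C)C(C)(C)C)CCC(=C)[C@]1(OSc2ccccc2)CC[C@@](C)(Cl)[C@H](Br)C1 | intermediate
24 | (1S,3R,4R)-3-bromo-1-[(5R)-5-[tert-butyl(dimethyl)silyl]oxy-6-methylhepta-1,6-dien-2-yl]-4-chloro-4-methylcyclohexan-1-ol | C=C(C)[C@H](O[Si](C)(C)C(C)(C)C)CCC(=C)[C@]1(O)CC[C@@](C)(Cl)[C@H](Br)C1 | intermediate
25 | (1S,3R,4R)-3-bromo-4-chloro-1-[(5R)-5-hydroxy-6-methylhepta-1,6-dien-2-yl]-4-methylcyclohexan-1-ol | C=C(C)[C@H](O)CCC(=C)[C@]1(O)CC[C@@](C)(Cl)[C@H](Br)C1 | target

## Step count and risks

Total step count: 13. Longest linear sequence: 9 steps (steps 1 to 5 and 10 to 13).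

**Step 5 (proposed new method).**
- What may go wrong: the inductive pull of the apex bromine may slow heterolysis of the fusion bond so far that chloride attacks the other cyclopropane bond, or that hydrogen bromide is lost from the enol.
- Fallback: it sets out from 7 and separates C–C cleavage from C–Cl formation, using known reaction types. The classical solvolytic opening of 5-alkylbicyclo[3.1.0]hexan-2-ones in aqueous H2SO4/THF lets water enter at the tertiary carbon with inversion. This should give (3R,4R)-3-bromo-4-hydroxy-4-methylcyclohexan-1-one F1.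
- Return to the route: SOCl2 in Et2O at low temperature then turns the tertiary alcohol into the chloride by way of the bromine-bridged cation, with overall retention and chloride anti to bromine. The route is rejoined at 9.

**Step 12.**
- What may go wrong: because the sulfoxide–sulfenate equilibrium is reversible, facial discrimination at C1 may be poor, and phosphite may attack the halides slowly.
- Fallback: it sets out from 20 and replaces the reversible oxygen transfer by an irreversible one. O3ReOSiPh3-catalysed 1,3-transposition should give the primary allylic alcohol (5R)-2-[(3R,4R)-3-bromo-4-chloro-4-methylcyclohexylidene]-5-[tert-butyl(dimethyl)silyl]oxy-6-methylhept-6-en-1-ol F2.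
- Oxygen delivery: hydroxyl-directed epoxidation with VO(acac)2 and t-BuOOH should deliver oxygen to the alkene face away from the C–Br bond. This gives [(3S,5R,6R)-5-bromo-6-chloro-6-methyl-2-{(3R)-3-[tert-butyl(dimethyl)silyl]oxy-4-methylpent-4-en-1-yl}-1-oxaspiro[2.5]octan-2-yl]methanol F3.
- Return to the route: Dess–Martin oxidation gives the corresponding 1-oxaspiro[2.5]octane-2-carbaldehyde F4. Wharton transposition with hydrazine hydrate and acetic acid in methanol keeps the C1–O bond and turns the aldehyde carbon into the terminal methylene, rejoining the route at 24.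

**Step 4.**
- What may go wrong: the copper catalyst may discriminate poorly between the faces of the electron-poor trisubstituted vinyl bromide, and carbene dimerisation competes.
- Fallback: it sets out from 6 and moves the source of chirality from the catalyst to a resolution. Rh2(OAc)4 in CH2Cl2 should give racemic exo-6-bromo-5-methylbicyclo[3.1.0]hexan-2-one F5.
- Resolution: NaBH4 attacks anti to the cyclopropane and gives the cis alcohol (1R,2S,5R,6R)-6-bromo-5-methylbicyclo[3.1.0]hexan-2-ol F6 as the racemate. Lipase B from Candida antarctica with vinyl acetate should acetylate the (2R) antipode to (1S,2R,5S,6S)-6-bromo-5-methylbicyclo[3.1.0]hexan-2-yl acetate F7.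
- Return to the route: the unreacted F6 is separated and oxidised with Dess–Martin periodinane, rejoining the route at 7.

## Further compounds

F1 | step 5 | (3R,4R)-3-bromo-4-hydroxy-4-methylcyclohexan-1-one | O=C1CC[C@@](C)(O)[C@H](Br)C1
F2 | step 12 | (5R)-2-[(3R,4R)-3-bromo-4-chloro-4-methylcyclohexylidene]-5-[tert-butyl(dimethyl)silyl]oxy-6-methylhept-6-en-1-ol (alkene isomers) | C=C(C)[C@H](O[Si](C)(C)C(C)(C)C)CCC(CO)=C1CC[C@@](C)(Cl)[C@H](Br)C1
F3 | step 12 | [(3S,5R,6R)-5-bromo-6-chloro-6-methyl-2-{(3R)-3-[tert-butyl(dimethyl)silyl]oxy-4-methylpent-4-en-1-yl}-1-oxaspiro[2.5]octan-2-yl]methanol (both C2 epimers) | C=C(C)[C@H](O[Si](C)(C)C(C)(C)C)CCC1(CO)O[C@]12CC[C@@](C)(Cl)[C@H](Br)C2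
F4 | step 12 | (3S,5R,6R)-5-bromo-6-chloro-6-methyl-2-{(3R)-3-[tert-butyl(dimethyl)silyl]oxy-4-methylpent-4-en-1-yl}-1-oxaspiro[2.5]octane-2-carbaldehyde (both C2 epimers) | C=C(C)[C@H](O[Si](C)(C)C(C)(C)C)CCC1(C=O)O[C@]12CC[C@@](C)(Cl)[C@H](Br)C2
F5 | step 4 | racemic exo-6-bromo-5-methylbicyclo[3.1.0]hexan-2-one | O=C1CCC2(C)C(Br)C12
F6 | step 4 | (1R,2S,5R,6R)-6-bromo-5-methylbicyclo[3.1.0]hexan-2-ol | O[C@H]1CC[C@@]2(C)[C@H](Br)[C@@H]12
F7 | step 4 | (1S,2R,5S,6S)-6-bromo-5-methylbicyclo[3.1.0]hexan-2-yl acetate | CC(=O)O[C@@H]1CC[C@]2(C)[C@@H](Br)[C@H]12
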